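**Retrosynthetic overview**
1. The target is constitutionally symmetric: two identical diaryl ethers (benzoate ring A–O–resorcinol ring B) hang through CH2 groups on C4 and C6 of a central orcinol ring C.
2. Key disconnection: both ring B–CH2 bonds, made in one pot from bis-Mannich base 17 (a latent bis-ortho-quinone methide of ring C) and two molecules of diaryl ether 14. The second alkylation joins 14 to the half that already holds ring C and the other diaryl ether.
3. Enabling feature: each CH2 carbon sits on ring C ortho to one phenolic oxygen and para to the other, so its amine leaves to give a quinone methide. It bonds to the ring B carbon lying between two OH groups; Br on ring B and I on ring C block the other activated CH positions and are removed in the last step.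
4. Diaryl ether 14: SNAr of a Baeyer–Villiger-derived phenol (ring B, from orcylaldehyde) on a 2-fluoro-3-formylbenzoate (ring A, from 3-fluoro-5-methylphenol by ortho-lithiation/formylation, bromination and carbonylation).
5. No ring is constructed: the three arenes are bought (3-fluoro-5-methylphenol, orcylaldehyde, orcinol) and only substituted.

Key step: step 12

Remark: the target has no stereocentre and no configurationally stable stereogenic element; it is achiral, so no stereocontrol is needed.

**Step 1**
Reactants: 1 3-fluoro-5-methylphenol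
Product: 2 1-fluoro-3-(methoxymethoxy)-5-methylbenzene
Conditions: MOMCl, i-Pr2NEt, CH2Cl2, 0 °C → rt
Reagents that add atoms: chloromethyl methyl ether, COCCl
Why: O-alkylation of the phenol (MOM ether formation) should be clean and installs the acetal oxygen that directs the next metalation.

**Step 2**
Reactants: 2 1-fluoro-3-(methoxymethoxy)-5-methylbenzene
Product: 5 2-fluoro-6-(methoxymethoxy)-4-methylbenzaldehyde, via aryllithium 3 (not isolated), via lithium aminoalkoxide 4 (not isolated)
Conditions: n-BuLi, THF, −78 °C; DMF, −78 → 0 °C; H2O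
Reagents that add atoms: N,N-dimethylformamide, CN(C)C=O
Why: Directed ortho-metalation should occur at the CH flanked by F and OMOM (two cooperating ortho directors), and formylation of the aryllithium with DMF at −78 °C avoids LiF loss to a benzyne.

**Step 3**
Reactants: 5 2-fluoro-6-(methoxymethoxy)-4-methylbenzaldehyde
Product: 6 3-bromo-2-fluoro-6-(methoxymethoxy)-4-methylbenzaldehyde
Conditions: NBS, DMF, 0 °C → rt, dark
Reagents that add atoms: N-bromosuccinimide, O=C1CCC(=O)N1Br
Why: Electrophilic aromatic bromination should go para to the OMOM donor (between F and CH3), the other free CH being only ortho to OMOM and more hindered.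

**Step 4**
Reactants: 6 3-bromo-2-fluoro-6-(methoxymethoxy)-4-methylbenzaldehyde
Product: 7 methyl 2-fluoro-3-formyl-4-(methoxymethoxy)-6-methylbenzoate
Conditions: Pd(OAc)2, Xantphos, CO (5 bar), Et3N, MeOH, 90 °C
Reagents that add atoms: carbon monoxide, [C-]#[O+]; methanol, CO
Why: Pd-catalysed methoxycarbonylation of the aryl bromide should tolerate the aldehyde, the fluoride and the MOM ether and places the ester between F and CH3.

**Step 5**
Reactants: 8 2,4-dihydroxy-6-methylbenzaldehyde (orcylaldehyde)
Product: 9 3-bromo-4,6-dihydroxy-2-methylbenzaldehyde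
Conditions: NBS (1.0 equiv), MeCN, −20 → 0 °C
Reagents that add atoms: N-bromosuccinimide, O=C1CCC(=O)N1Br
Why: Electrophilic bromination should enter para to the chelated 6-OH and ortho to the free 4-OH (the carbon next to CH3), the site at which orcylaldehyde is known to be chlorinated.

**Step 6**
Reactants: 9 3-bromo-4,6-dihydroxy-2-methylbenzaldehyde
Product: 10 3-bromo-4,6-bis(methoxymethoxy)-2-methylbenzaldehyde
Conditions: NaH, MOMCl, DMF, 0 °C → rt
Reagents that add atoms: chloromethyl methyl ether, COCCl
Why: Double O-alkylation of the sodium phenoxides (NaH is needed for the hydrogen-bonded 6-OH) should give the bis-MOM ether.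

**Step 7**
Reactants: 10 3-bromo-4,6-bis(methoxymethoxy)-2-methylbenzaldehyde
Product: 12 3-bromo-4,6-bis(methoxymethoxy)-2-methylphenol, via aryl formate 11 (not isolated)
Conditions: mCPBA, CH2Cl2, 0 °C → rt; K2CO3 (cat.), MeOH, rt
Reagents that add atoms: 3-chloroperoxybenzoic acid, OOC(=O)c1cccc(Cl)c1
Why: Baeyer–Villiger (Dakin-type) oxidation should proceed with migration of the electron-rich aryl group to the formate, which methanolysis cleaves to the phenol whose oxygen lies between CH3 and OMOM.

**Step 8**
Reactants: 12 3-bromo-4,6-bis(methoxymethoxy)-2-methylphenol; 7 methyl 2-fluoro-3-formyl-4-(methoxymethoxy)-6-methylbenzoate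
Product: 13 methyl 2-[3-bromo-4,6-bis(methoxymethoxy)-2-methylphenoxy]-3-formyl-4-(methoxymethoxy)-6-methylbenzoate
Conditions: K2CO3, DMF, 60 °C, N2
Reagents that add atoms: none
Why: SNAr should be fast because the fluoride is flanked by an ortho formyl and an ortho ester group, 12 has a single free phenol, and the MOM group keeps ring A from becoming a deactivating phenoxide.

**Step 9**
Reactants: 13 methyl 2-[3-bromo-4,6-bis(methoxymethoxy)-2-methylphenoxy]-3-formyl-4-(methoxymethoxy)-6-methylbenzoate
Product: 14 methyl 2-(3-bromo-4,6-dihydroxy-2-methylphenoxy)-3-formyl-4-hydroxy-6-methylbenzoate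
Conditions: 3 M HCl, MeOH, 45 °C; aqueous work-up
Reagents that add atoms: none
Why: Acid-catalysed acetal exchange with methanol should remove all three MOM groups, while the methyl ester and the diaryl ether persist and any dimethyl acetal of the aldehyde reverts on aqueous work-up.

**Step 10**
Reactants: 15 5-methylbenzene-1,3-diol (orcinol)
Product: 16 2-iodo-5-methylbenzene-1,3-diol
Conditions: I2, NaHCO3, H2O–THF, 0 °C
Reagents that add atoms: iodine, II
Why: Iodination of resorcinols with I2/NaHCO3 is known to select the carbon between the two hydroxyl groups, which blocks that position of ring C.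

**Step 11**
Reactants: 16 2-iodo-5-methylbenzene-1,3-diol
Product: 17 4,6-bis[(dimethylamino)methyl]-2-iodo-5-methylbenzene-1,3-diol
Conditions: CH2(NMe2)2 (2.3 equiv), EtOH, rt → 50 °C
Reagents that add atoms: bis(dimethylamino)methane, CN(C)CN(C)C
Why: Phenolic Mannich aminomethylation can only occur at C4 and C6, the two remaining ring carbons, each ortho to one OH and para to the other.

**Step 12**
Reactants: 17 4,6-bis[(dimethylamino)methyl]-2-iodo-5-methylbenzene-1,3-diol; 14 methyl 2-(3-bromo-4,6-dihydroxy-2-methylphenoxy)-3-formyl-4-hydroxy-6-methylbenzoate (2.1 equiv)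
Product: 21 dimethyl 2,2'-{(4,6-dihydroxy-5-iodo-2-methyl-1,3-phenylene)bis[methylene(5-bromo-2,4-dihydroxy-6-methyl-3,1-phenylene)oxy]}bis(3-formyl-4-hydroxy-6-methylbenzoate), via quinone methide 18 (not isolated), via mono-adduct 19 (not isolated), via second quinone methide 20 (not isolated)
Conditions: 1,4-dioxane, 95 °C, slow N2 sweep
Reagents that add atoms: none
Why: The acidic phenols of 14 protonate a CH2NMe2 arm of 17, which loses Me2NH by 1,4-elimination through the ortho phenol to give ortho-quinone methide 18; C5 of the phenoxy ring of 14 (the CH between its two OH groups) adds in a conjugate Friedel–Crafts fashion and tautomerisation rearomatises both rings to 19, and the second arm repeats this via 20, the C–C bond formed there joining a whole diaryl ether to the half that already holds ring C and the other diaryl ether. The closest known reaction type is the thermal generation of ortho-quinone methides from phenolic Mannich bases and their capture by electron-rich phenols, the usual way to methylene-bridged polyphenols. No ring is closed and no stereocentre is formed; three components are joined in one operation. The step needs site selectivity on ring B, C- over O-alkylation and no self-condensation of the electrophile: the bromine of 14 occupies the only other activated carbon of ring B (ortho to 4-OH, para to 6-OH), so C5 is its sole free nucleophilic carbon (the tactic known from halogen-blocked resorcinols), and the iodine of 17 occupies the CH between the two OH groups of ring C, so neither 17 nor 19 can act as a carbon nucleophile and oligomerise. Ring A is deactivated by its formyl and ester groups, and O-alkylation by the quinone methide is reversible at 95 °C and should drain to the C-benzylated product. The nitrogen sweep removes the volatile Me2NH before it can condense with the formyl groups.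

**Step 13**
Reactants: 21 dimethyl 2,2'-{(4,6-dihydroxy-5-iodo-2-methyl-1,3-phenylene)bis[methylene(5-bromo-2,4-dihydroxy-6-methyl-3,1-phenylene)oxy]}bis(3-formyl-4-hydroxy-6-methylbenzoate)
Product: 22 praesorether G, dimethyl 2,2'-{(4,6-dihydroxy-2-methyl-1,3-phenylene)bis[methylene(2,4-dihydroxy-6-methyl-3,1-phenylene)oxy]}bis(3-formyl-4-hydroxy-6-methylbenzoate)
Conditions: H2 (1 atm), 10% Pd/C, Et3N, EtOAc–MeOH, rt, monitored and stopped at full dehalogenation
Reagents that add atoms: none
Why: Pd-catalysed hydrogenolysis of the aryl C–I and C–Br bonds (hydrodehalogenation) should be faster than reduction of the chelated, doubly ortho-substituted formyl groups, which are known to survive such conditions in this compound class, and the esters, diaryl ethers and diarylmethane links are inert.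

**Compound list**
1 | 3-fluoro-5-methylphenol | Cc1cc(O)cc(F)c1 | starting material
2 | 1-fluoro-3-(methoxymethoxy)-5-methylbenzene | COCOc1cc(C)cc(F)c1 | intermediate
3 | [2-fluoro-6-(methoxymethoxy)-4-methylphenyl]lithium | [Li]c1c(F)cc(C)cc1OCOC | intermediate (not isolated)
4 | lithium (dimethylamino)[2-fluoro-6-(methoxymethoxy)-4-methylphenyl]methanolate, racemic | CN(C)C(O[Li])c1c(F)cc(C)cc1OCOC | intermediate (not isolated)
5 | 2-fluoro-6-(methoxymethoxy)-4-methylbenzaldehyde | O=Cc1c(F)cc(C)cc1OCOC | intermediate
6 | 3-bromo-2-fluoro-6-(methoxymethoxy)-4-methylbenzaldehyde | O=Cc1c(F)c(Br)c(C)cc1OCOC | intermediate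
7 | methyl 2-fluoro-3-formyl-4-(methoxymethoxy)-6-methylbenzoate | COC(=O)c1c(C)cc(OCOC)c(C=O)c1F | intermediate
8 | 2,4-dihydroxy-6-methylbenzaldehyde (orcylaldehyde) | Cc1cc(O)cc(O)c1C=O | starting material
9 | 3-bromo-4,6-dihydroxy-2-methylbenzaldehyde | O=Cc1c(C)c(Br)c(O)cc1O | intermediate
10 | 3-bromo-4,6-bis(methoxymethoxy)-2-methylbenzaldehyde | O=Cc1c(C)c(Br)c(OCOC)cc1OCOC | intermediate
11 | 3-bromo-4,6-bis(methoxymethoxy)-2-methylphenyl formate | O=COc1c(C)c(Br)c(OCOC)cc1OCOC | intermediate (not isolated)
12 | 3-bromo-4,6-bis(methoxymethoxy)-2-methylphenol | Oc1c(C)c(Br)c(OCOC)cc1OCOC | intermediate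
13 | methyl 2-[3-bromo-4,6-bis(methoxymethoxy)-2-methylphenoxy]-3-formyl-4-(methoxymethoxy)-6-methylbenzoate | COC(=O)c1c(C)cc(OCOC)c(C=O)c1Oc1c(C)c(Br)c(OCOC)cc1OCOC | intermediate
14 | methyl 2-(3-bromo-4,6-dihydroxy-2-methylphenoxy)-3-formyl-4-hydroxy-6-methylbenzoate | COC(=O)c1c(C)cc(O)c(C=O)c1Oc1c(C)c(Br)c(O)cc1O | intermediate
15 | 5-methylbenzene-1,3-diol (orcinol) | Cc1cc(O)cc(O)c1 | starting material
16 | 2-iodo-5-methylbenzene-1,3-diol | Cc1cc(O)c(I)c(O)c1 | intermediate
17 | 4,6-bis[(dimethylamino)methyl]-2-iodo-5-methylbenzene-1,3-diol | CN(C)Cc1c(C)c(CN(C)C)c(O)c(I)c1O | intermediate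
18 | 4-[(dimethylamino)methyl]-3-hydroxy-2-iodo-5-methyl-6-methylidenecyclohexa-2,4-dien-1-one | C=C1C(=O)C(I)=C(O)C(CN(C)C)=C1C | intermediate (not isolated)
19 | methyl 2-[3-bromo-5-({3-[(dimethylamino)methyl]-4,6-dihydroxy-5-iodo-2-methylphenyl}methyl)-4,6-dihydroxy-2-methylphenoxy]-3-formyl-4-hydroxy-6-methylbenzoate | COC(=O)c1c(C)cc(O)c(C=O)c1Oc1c(C)c(Br)c(O)c(Cc2c(O)c(I)c(O)c(CN(C)C)c2C)c1O | intermediate (not isolated)
20 | methyl 2-{3-bromo-4,6-dihydroxy-5-[(6-hydroxy-5-iodo-2-methyl-3-methylidene-4-oxocyclohexa-1,5-dien-1-yl)methyl]-2-methylphenoxy}-3-formyl-4-hydroxy-6-methylbenzoate | C=C1C(=O)C(I)=C(O)C(Cc2c(O)c(Br)c(C)c(Oc3c(C=O)c(O)cc(C)c3C(=O)OC)c2O)=C1C | intermediate (not isolated)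
21 | dimethyl 2,2'-{(4,6-dihydroxy-5-iodo-2-methyl-1,3-phenylene)bis[methylene(5-bromo-2,4-dihydroxy-6-methyl-3,1-phenylene)oxy]}bis(3-formyl-4-hydroxy-6-methylbenzoate) | COC(=O)c1c(C)cc(O)c(C=O)c1Oc1c(C)c(Br)c(O)c(Cc2c(O)c(I)c(O)c(Cc3c(O)c(Br)c(C)c(Oc4c(C=O)c(O)cc(C)c4C(=O)OC)c3O)c2C)c1O | intermediate
22 | praesorether G, dimethyl 2,2'-{(4,6-dihydroxy-2-methyl-1,3-phenylene)bis[methylene(2,4-dihydroxy-6-methyl-3,1-phenylene)oxy]}bis(3-formyl-4-hydroxy-6-methylbenzoate) | COC(=O)c1c(C)cc(O)c(C=O)c1Oc1c(C)cc(O)c(Cc2c(O)cc(O)c(Cc3c(O)cc(C)c(Oc4c(C=O)c(O)cc(C)c4C(=O)OC)c3O)c2C)c1O | target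

**Step count and risks**
Total step count: 13. Longest linear sequence: 8 steps (steps 1, 2, 3, 4, 8, 9, 12, 13).

Steps most likely to fail:

1. Step 12. The liberated dimethylamine may condense with the formyl groups and aminoalkylate ring B, the second alkylation may stall at the mono-adduct, or iodine may be lost or migrate at 95 °C. The fallback sets out from 17 and 14 and comes back at 21. 17 would be N-methylated on both arms with iodomethane (MeCN, rt) to [(4,6-dihydroxy-5-iodo-2-methyl-1,3-phenylene)bis(methylene)]bis(trimethylammonium) diiodide F1. F1 and 14 (2.1 equiv) with NaHCO3 in MeCN–H2O at rt should then lose trimethylamine on phenoxide formation to the ammonium quinone methide F2, which 14 traps at C5 to give the ammonium mono-adduct F3. F3 loses trimethylamine to quinone methide 20 of the main route, which a second molecule of 14 captures to give 21. This base-triggered 1,4-elimination of a quaternary benzylammonium salt is known chemistry, runs at room temperature and releases only a tertiary amine.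

2. Step 13. The formyl groups may be over-reduced, iodide may poison the catalyst, or the hindered bromines may be removed incompletely. The fallback sets out from 21 and comes back at 22. 21 would be heated with Na2SO3, L-ascorbic acid and Et3N in MeOH–H2O at 65 °C, the reductive protodehalogenation known for unblocking halogen-blocked resorcinols after Friedel–Crafts alkylation; it works by ipso-protonation and halogen transfer to sulfite and does not reduce aldehydes (sulfite adducts of the formyl groups revert on acidic work-up). This fallback makes no new compound (F0).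

3. Step 5. Bromination may occur at the carbon between the two hydroxyl groups or twice, which would put the blocking group in the wrong place. The fallback sets out from 8 and comes back at 10. 8 would first be converted with NaH and MOMCl in DMF into 2,4-bis(methoxymethoxy)-6-methylbenzaldehyde F4, and F4 then brominated with NBS in DMF. With both oxygens alkylated, the carbon between them is doubly ortho-flanked, and bromine should enter para to the 2-OMOM group, next to the methyl group, which gives 10 directly.

**Further compounds**
F1 | step 12 | [(4,6-dihydroxy-5-iodo-2-methyl-1,3-phenylene)bis(methylene)]bis(trimethylammonium) diiodide | C[N+](C)(C)Cc1c(C)c(C[N+](C)(C)C)c(O)c(I)c1O.[I-].[I-]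
F2 | step 12 | [(6-hydroxy-5-iodo-2-methyl-3-methylidene-4-oxocyclohexa-1,5-dien-1-yl)methyl]trimethylammonium iodide | C=C1C(=O)C(I)=C(O)C(C[N+](C)(C)C)=C1C.[I-]
F3 | step 12 | ({3-[(3-bromo-2,6-dihydroxy-5-{[2-formyl-3-hydroxy-6-(methoxycarbonyl)-5-methylphenyl]oxy}-4-methylphenyl)methyl]-4,6-dihydroxy-5-iodo-2-methylphenyl}methyl)trimethylammonium iodide | COC(=O)c1c(C)cc(O)c(C=O)c1Oc1c(C)c(Br)c(O)c(Cc2c(O)c(I)c(O)c(C[N+](C)(C)C)c2C)c1O.[I-]
F0 | step 13 | none | none
F4 | step 5 | 2,4-bis(methoxymethoxy)-6-methylbenzaldehyde | O=Cc1c(C)cc(OCOC)cc1OCOC
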